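**Strategy.** Everything rests on cutting the tetrahydrofuran ring (O1, C2–C5; aryl on C2 and C5, hydroxymethyl carbons C3a and C4a on C3 and C4, all on one face, meso) at O1–C5 and C2–C3. The feature used is the 1,3-spacing of benzylic, oxygenated C5 and C3. With an extra ester on C3, carbons C3–C4–C5 form a push–pull cyclopropane, and O1=C2 is an acylated syringaldehyde. One Lewis-acid (3+2) annulation builds the ring, inverts C5 (trans cyclopropane gives 4,5-cis) and sets C2 cis to C5. The precursor is a trans-2-aryl-3-(silyloxymethyl)cyclopropane-1,1-diester with an acylated donor phenol. Freeing C4a–OH later lactonises the cis ester and locks C3.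

Key step: step 6

Assumption: the four stereodescriptors of the target translate into the all-cis, meso isomer, so the absolute sense of the chiral intermediates is irrelevant; they are drawn as the enantiomer that the (S)-amine of step 3 should favour, and the racemate would serve equally.

Abbreviations: Ar = 3,5-dimethoxy-4-(pivaloyloxy)phenyl; TBDPS = tert-butyldiphenylsilyl; atom labels O1, C2–C5, C3a, C4a as in the first paragraph.

**Step 1**
Reactants: 1 syringaldehyde; 2 pivaloyl chloride
Product: 3 4-formyl-2,6-dimethoxyphenyl pivalate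
Conditions: PivCl (1.2 equiv), Et3N (1.5 equiv), DMAP (5 mol %), CH2Cl2, 0 °C to rt
Reagents that add atoms: pivaloyl chloride (2), CC(C)(C)C(=O)Cl
Why: DMAP-catalysed O-acylation of a phenol; the pivalate has no α-hydrogen, is shielded by both ortho methoxy groups and lowers the ring from a strong to a moderate donor, which both later partners need.

**Step 2**
Reactants: 3 4-formyl-2,6-dimethoxyphenyl pivalate; 4 (triphenylphosphoranylidene)acetaldehyde
Product: 5 2,6-dimethoxy-4-[(E)-3-oxoprop-1-enyl]phenyl pivalate
Conditions: 4 (1.05 equiv), toluene, 80 °C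
Reagents that add atoms: (triphenylphosphoranylidene)acetaldehyde (4), O=CC=P(c1ccccc1)(c1ccccc1)c1ccccc1
Why: Wittig olefination with a formyl-stabilised ylide, which is inherently E-selective; holding the ylide near one equivalent suppresses a second homologation of the enal.

**Step 3**
Reactants: 5 2,6-dimethoxy-4-[(E)-3-oxoprop-1-enyl]phenyl pivalate; 6 dimethyl 2-bromomalonate
Product: 7 dimethyl (2S,3R)-2-Ar-3-formylcyclopropane-1,1-dicarboxylate (Ar and CHO trans)
Conditions: 6 (1.2 equiv), (S)-2-[diphenyl(trimethylsilyloxy)methyl]pyrrolidine (20 mol %), 2,6-lutidine (1.1 equiv), CH2Cl2, 0 °C to rt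
Reagents that add atoms: dimethyl 2-bromomalonate (6), COC(=O)C(Br)C(=O)OC
Why: Michael-initiated ring closure under iminium–enamine catalysis, in which bromomalonate adds to the β-carbon on the iminium face left open by the bulky pyrrolidine substituent (sets C5) and the enamine then displaces bromide 3-exo-tet with Ar and the enamine carbon anti, so the E geometry of 5 becomes the trans relation C4/C5.

**Step 4**
Reactants: 7 dimethyl (2S,3R)-2-Ar-3-formylcyclopropane-1,1-dicarboxylate
Product: 8 dimethyl (2S,3R)-2-Ar-3-(hydroxymethyl)cyclopropane-1,1-dicarboxylate (trans)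
Conditions: NaBH4 (0.6 equiv), THF/MeOH 4:1, −20 °C, short contact; NaH2PO4/Na2HPO4 buffer (pH 7) quench; crude used at once
Reagents that add atoms: none
Why: Chemoselective borohydride reduction of an aldehyde beside methyl and aryl esters; low temperature, brief exposure and a buffered quench hold back attack of the new alkoxide on the ester cis to it.

**Step 5**
Reactants: 8 dimethyl (2S,3R)-2-Ar-3-(hydroxymethyl)cyclopropane-1,1-dicarboxylate; 9 tert-butyl(chloro)diphenylsilane
Product: 10 dimethyl (2S,3R)-2-Ar-3-[(tert-butyldiphenylsilyloxy)methyl]cyclopropane-1,1-dicarboxylate (trans)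
Conditions: TBDPSCl (1.2 equiv), imidazole (2.5 equiv), CH2Cl2, 0 °C to rt
Reagents that add atoms: tert-butyl(chloro)diphenylsilane (9), CC(C)(C)[Si](Cl)(c1ccccc1)c1ccccc1
Why: Imidazole-promoted silylation of a primary alcohol; an acid-robust silyl ether is preferred to an acyl group because it cannot bridge to C5 as a neighbouring group in step 6 and can later be removed without touching the aryl pivalates.

**Step 6**
Reactants: 10 dimethyl (2S,3R)-2-Ar-3-[(tert-butyldiphenylsilyloxy)methyl]cyclopropane-1,1-dicarboxylate; 3 4-formyl-2,6-dimethoxyphenyl pivalate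
Product: 11 dimethyl (2R,4R,5R)-2,5-di-Ar-4-[(tert-butyldiphenylsilyloxy)methyl]tetrahydrofuran-3,3-dicarboxylate (2,5-cis and 4,5-cis)
Conditions: 3 (2.5 equiv), Sn(OTf)2 (10 mol %), 4 Å molecular sieves, CH2Cl2, rt
Reagents that add atoms: 4-formyl-2,6-dimethoxyphenyl pivalate (3), COc1cc(C=O)cc(OC)c1OC(=O)C(C)(C)C
Why: Sn(OTf)2 chelates both ester carbonyls of 10 and polarises C3–C5, the only ring bond flanked by a cation-stabilising aryl group and the diester, so the carbonyl oxygen of 3 attacks C5 opposite to C3 in an SN2-like opening (O1–C5 made, C5 inverted, C4 untouched). The released tin malonate enolate then adds to the tethered aryl-oxocarbenium carbon (C2–C3 made), closing the tetrahydrofuran in a formal 5-endo-trig mode with an exocyclic enolate, feasible because the acceptor is a cation, as in Prins-type closures. This is the established Lewis-acid-catalysed (3+2) annulation of 2-arylcyclopropane-1,1-diesters with aldehydes, known also for 2,3-trans-disubstituted members. Inversion turns the trans Ar/CH2O relation of 10 into 4,5-cis, and the one new centre, C2, is set by an envelope transition state that keeps both aryl groups pseudo-equatorial (2,5-cis); C3 carries two equal esters and is not yet stereogenic. The step needs substitution to outrun ionisation at C5: the para acyloxy group and two meta methoxy groups (no resonance donation to C5) make the arene a donor of roughly phenyl strength, excess aldehyde keeps capture fast, and the silyl ether cannot participate. A catalytic metal load and prompt quench guard against reversible C2–C3 cleavage, which would leak towards the 2,5-trans isomer.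

**Step 7**
Reactants: 11 dimethyl (2R,4R,5R)-2,5-di-Ar-4-[(tert-butyldiphenylsilyloxy)methyl]tetrahydrofuran-3,3-dicarboxylate
Product: 13 cis-fused lactone ester methyl 4,6-di-Ar-3-oxotetrahydro-1H,3H-furo[3,4-c]furan-3a-carboxylate (C3a carbonyl bridged through O to C4a on the aryl-bearing face; CO2Me on C3 on the opposite face), via hydroxy diester 12 (not isolated)
Conditions: HF·pyridine, THF, 0 °C to rt; then TsOH·H2O (5 mol %), CH2Cl2, rt
Reagents that add atoms: none
Why: Fluoride desilylation followed by acid-assisted γ-lactonisation (5-exo-trig), in which C4a–OH can reach only the C3 ester on its own face because only the cis-fused 5,5-bicycle is attainable, so the geminal diester is desymmetrised and C3a is fixed cis to C4a.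

**Step 8**
Reactants: 13 cis-fused lactone ester
Product: 14 all-cis lactone 4,6-di-Ar-tetrahydro-1H,3H-furo[3,4-c]furan-1-one (cis ring fusion; both Ar groups on the face of the tetrahydrofuran that carries the lactone ring)
Conditions: LiCl (3 equiv), H2O (3 equiv), DMSO, 140 °C
Reagents that add atoms: none
Why: Krapcho dealkoxycarbonylation, in which chloride demethylates the exposed convex-face ester, CO2 departs and the lactone enolate is protonated at C3, where the convex face is the open one and only the cis-fused bicycle is viable, so kinetic and thermodynamic control both place H3 cis to H4.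

**Step 9**
Reactants: 14 all-cis lactone
Product: 15 meso-(2R,3R,4S,5S)-2,5-bis(4-hydroxy-3,5-dimethoxyphenyl)tetrahydrofuran-3,4-dimethanol (all-cis; target CNP0170897.3)
Conditions: LiAlH4 (4 equiv), THF, 0 °C to rt; EtOAc quench, aq potassium sodium tartrate, adjusted to pH 6–7 with NaH2PO4
Reagents that add atoms: none
Why: Hydride reduction of the lactone to the 1,4-diol with simultaneous reductive cleavage of both aryl pivalates; no stereocentre is touched, and a cold, near-neutral work-up avoids quinone-methide epimerisation at C2 and C5 of the free bisphenol.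

**Compound list**

| No. | Name | SMILES | Role |
|---|---|---|---|
| 1 | syringaldehyde | COc1cc(C=O)cc(OC)c1O | starting material |
| 2 | pivaloyl chloride | CC(C)(C)C(=O)Cl | starting material |
| 3 | 4-formyl-2,6-dimethoxyphenyl pivalate | COc1cc(C=O)cc(OC)c1OC(=O)C(C)(C)C | intermediate |
| 4 | (triphenylphosphoranylidene)acetaldehyde | O=CC=P(c1ccccc1)(c1ccccc1)c1ccccc1 | starting material |
| 5 | 2,6-dimethoxy-4-[(E)-3-oxoprop-1-enyl]phenyl pivalate | COc1cc(/C=C/C=O)cc(OC)c1OC(=O)C(C)(C)C | intermediate |
| 6 | dimethyl 2-bromomalonate | COC(=O)C(Br)C(=O)OC | starting material |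
| 7 | dimethyl (2S,3R)-2-Ar-3-formylcyclopropane-1,1-dicarboxylate (trans) | COC(=O)C1(C(=O)OC)[C@H](c2cc(OC)c(OC(=O)C(C)(C)C)c(OC)c2)[C@H]1C=O | intermediate |
| 8 | dimethyl (2S,3R)-2-Ar-3-(hydroxymethyl)cyclopropane-1,1-dicarboxylate (trans) | COC(=O)C1(C(=O)OC)[C@H](c2cc(OC)c(OC(=O)C(C)(C)C)c(OC)c2)[C@H]1CO | intermediate |
| 9 | tert-butyl(chloro)diphenylsilane | CC(C)(C)[Si](Cl)(c1ccccc1)c1ccccc1 | starting material |
| 10 | dimethyl (2S,3R)-2-Ar-3-[(tert-butyldiphenylsilyloxy)methyl]cyclopropane-1,1-dicarboxylate (trans) | COC(=O)C1(C(=O)OC)[C@H](c2cc(OC)c(OC(=O)C(C)(C)C)c(OC)c2)[C@H]1CO[Si](c3ccccc3)(c3ccccc3)C(C)(C)C | intermediate |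
| 11 | dimethyl (2R,4R,5R)-2,5-di-Ar-4-[(tert-butyldiphenylsilyloxy)methyl]tetrahydrofuran-3,3-dicarboxylate (2,5-cis, 4,5-cis) | COc1cc([C@@H]2O[C@H](c3cc(OC)c(OC(=O)C(C)(C)C)c(OC)c3)C(C(=O)OC)(C(=O)OC)[C@@H]2CO[Si](c3ccccc3)(c3ccccc3)C(C)(C)C)cc(OC)c1OC(=O)C(C)(C)C | intermediate |
| 12 | dimethyl 2,5-di-Ar-4-(hydroxymethyl)tetrahydrofuran-3,3-dicarboxylate (2,5-cis, 4,5-cis) | COc1cc([C@@H]2O[C@H](c3cc(OC)c(OC(=O)C(C)(C)C)c(OC)c3)C(C(=O)OC)(C(=O)OC)[C@@H]2CO)cc(OC)c1OC(=O)C(C)(C)C | intermediate |
| 13 | methyl 4,6-di-Ar-3-oxotetrahydro-1H,3H-furo[3,4-c]furan-3a-carboxylate (cis-fused, both Ar on the lactone-bearing face) | COc1cc([C@@H]2O[C@H](c3cc(OC)c(OC(=O)C(C)(C)C)c(OC)c3)[C@]4(C(=O)OC)C(=O)OC[C@H]24)cc(OC)c1OC(=O)C(C)(C)C | intermediate |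
| 14 | 4,6-di-Ar-tetrahydro-1H,3H-furo[3,4-c]furan-1-one (cis-fused, both Ar on the lactone-bearing face) | COc1cc([C@@H]2O[C@H](c3cc(OC)c(OC(=O)C(C)(C)C)c(OC)c3)[C@@H]4C(=O)OC[C@H]24)cc(OC)c1OC(=O)C(C)(C)C | intermediate |
| 15 | meso all-cis 2,5-bis(4-hydroxy-3,5-dimethoxyphenyl)tetrahydrofuran-3,4-dimethanol | COc1cc([C@H]2O[C@@H](c3cc(OC)c(O)c(OC)c3)[C@@H](CO)[C@H]2CO)cc(OC)c1O | target |

**Total step count:** 9.
**Longest linear sequence:** 9 (1 → 3 → 5 → 7 → 8 → 10 → 11 → 13 → 14 → 15). Compound 3 enters twice, in steps 2 and 6.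

**Steps most likely to fail**

1. **Step 6.**
   - *Risk.* The deactivated, trisubstituted cyclopropane may open too slowly. Under more forcing Lewis acids it may ionise at C5, which loses the inversion that creates the 4,5-cis relation. It may also shed the C4 proton to give an open chain, or equilibrate at C2 through reversible C2–C3 cleavage.
   - *Fallback.* The cyclopropane is abandoned and all four centres are set by one-face hydrogenation of a furan. Setting out from 3, Roskamp homologation with ethyl diazoacetate (NbCl5 cat., CH2Cl2, rt) should give ethyl 3-Ar-3-oxopropanoate F1. Oxidative enolate dimerisation (NaH, then I2, THF) should give diethyl 2,3-bis(Ar-carbonyl)butanedioate F2. Paal–Knorr cyclodehydration (TsOH·H2O, toluene, reflux) should give diethyl 2,5-di-Ar-furan-3,4-dicarboxylate F3. Heterogeneous syn-hydrogenation (H2 under pressure, 5% Rh/Al2O3, EtOAc) should deliver all hydrogens to one face and give diethyl all-cis-2,5-di-Ar-tetrahydrofuran-3,4-dicarboxylate F4. LiAlH4 under the conditions of step 9 brings the material back to the route at 15.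

2. **Step 8.**
   - *Risk.* Hot, wet DMSO may hydrolyse the aryl pivalates, after which phenoxide-driven quinone-methide opening could scramble C2 or C5. Chloride may also attack C4a of the lactone, and the transient enolate may expel O1 from C2.
   - *Fallback.* Ester cleavage is separated from carbon loss so that neither stage is hot, wet and basic. Setting out from 13, acyl-oxygen hydrolysis of the methyl ester with Me3SnOH (1,2-dichloroethane, 75 °C, dilute HCl work-up, which also recloses any opened lactone) should give 4,6-di-Ar-3-oxotetrahydro-1H,3H-furo[3,4-c]furan-3a-carboxylic acid F5. This should decarboxylate under neutral, anhydrous conditions (toluene, 105 °C) with the same ring-fusion control at C3, rejoining the route at 14.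

3. **Step 4.**
   - *Risk.* The alkoxide formed on reduction may close prematurely onto the cis ester. Base may also trigger opening of the formylcyclopropane before reduction is complete.
   - *Fallback.* The protected hydroxymethyl group is installed before the three-membered ring exists. Setting out from 5, Luche reduction (NaBH4, CeCl3·7H2O, MeOH, 0 °C) should give 4-[(E)-3-hydroxyprop-1-enyl]-2,6-dimethoxyphenyl pivalate F6. Silylation with 9 (imidazole, CH2Cl2) should give 4-[(E)-3-(tert-butyldiphenylsilyloxy)prop-1-enyl]-2,6-dimethoxyphenyl pivalate F7. Stereospecific carbene transfer from dimethyl diazomalonate follows, with slow addition in CH2Cl2 and catalysis by Rh2(esp)2 (esp = α,α,α',α'-tetramethyl-1,3-benzenedipropanoate). It should carry the E geometry into the trans cyclopropane and rejoin the route at 10, as the racemate, which is sufficient for a meso target.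

**Further compounds**

F1 | step 6 | ethyl 3-[3,5-dimethoxy-4-(pivaloyloxy)phenyl]-3-oxopropanoate | CCOC(=O)CC(=O)c1cc(OC)c(OC(=O)C(C)(C)C)c(OC)c1
F2 | step 6 | diethyl 2,3-bis[3,5-dimethoxy-4-(pivaloyloxy)benzoyl]butanedioate (meso and racemic forms together; both centres vanish in the next operation) | CCOC(=O)C(C(=O)c1cc(OC)c(OC(=O)C(C)(C)C)c(OC)c1)C(C(=O)OCC)C(=O)c1cc(OC)c(OC(=O)C(C)(C)C)c(OC)c1
F3 | step 6 | diethyl 2,5-bis[3,5-dimethoxy-4-(pivaloyloxy)phenyl]furan-3,4-dicarboxylate | CCOC(=O)c1c(-c2cc(OC)c(OC(=O)C(C)(C)C)c(OC)c2)oc(-c2cc(OC)c(OC(=O)C(C)(C)C)c(OC)c2)c1C(=O)OCC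
F4 | step 6 | diethyl all-cis (meso) 2,5-bis[3,5-dimethoxy-4-(pivaloyloxy)phenyl]tetrahydrofuran-3,4-dicarboxylate | COc1cc([C@H]2O[C@@H](c3cc(OC)c(OC(=O)C(C)(C)C)c(OC)c3)[C@@H](C(=O)OCC)[C@H]2C(=O)OCC)cc(OC)c1OC(=O)C(C)(C)C
F5 | step 8 | 4,6-bis[3,5-dimethoxy-4-(pivaloyloxy)phenyl]-3-oxotetrahydro-1H,3H-furo[3,4-c]furan-3a-carboxylic acid (cis-fused, aryl groups on the lactone-bearing face) | COc1cc([C@@H]2O[C@H](c3cc(OC)c(OC(=O)C(C)(C)C)c(OC)c3)[C@]4(C(=O)O)C(=O)OC[C@H]24)cc(OC)c1OC(=O)C(C)(C)C
F6 | step 4 | 4-[(E)-3-hydroxyprop-1-enyl]-2,6-dimethoxyphenyl pivalate | COc1cc(/C=C/CO)cc(OC)c1OC(=O)C(C)(C)C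
F7 | step 4 | 4-[(E)-3-(tert-butyldiphenylsilyloxy)prop-1-enyl]-2,6-dimethoxyphenyl pivalate | COc1cc(/C=C/CO[Si](c2ccccc2)(c2ccccc2)C(C)(C)C)cc(OC)c1OC(=O)C(C)(C)C
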